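**Strategy.** Ring A (the filicinic ring) is read as a ketene trimer in which oxygenated carbons alternate with C(CH3)2, the acyl-bearing carbon and the benzyl-bearing carbon. Both ring bonds that flank the C(OH)=C(CH2Ar) pair are made in one operation, a two-carbon ring expansion. The enolate of a dihydrocoumarin, in which ring B is tied to that pair through its ortho phenol oxygen, adds to 3-ethoxy-4,4-dimethylcyclobutenone. The alkoxide opens the four-membered ring, and the freed C(CH3)2 terminus closes on the lactone carbonyl and releases the phenol. The step exploits the quaternary carbon, the 1,3,5-oxygen pattern of ring A and the hydroxyl ortho to the methylene bridge.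

Key step: step 4

Remark on the chemistry: ring A is a rapidly equilibrating enol/β-triketone system. Every compound that contains it is drawn as the tautomer matching the target drawing, and the target is achiral.

**Step 1**
Reactants: 1 2,5-dimethylbenzene-1,3-diol (2,5-dimethylresorcinol); 2 acrylic acid
Product: 3 7-hydroxy-5,8-dimethyl-3,4-dihydro-2H-chromen-2-one
Conditions: 2 (1.05 equiv), sulfonic acid resin Amberlyst-15, toluene, reflux, Dean–Stark trap
Reagents that add atoms: none
Why: Acid-catalysed Friedel–Crafts conjugate addition (hydroarylation) of the activated resorcinol to acrylic acid, followed by lactonisation with the neighbouring hydroxyl, is a known one-pot dihydrocoumarin synthesis, and since the two free ring positions of 1 are equivalent only one regioisomer can form and no stereocentre is created.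

**Step 2**
Reactants: 3 7-hydroxy-5,8-dimethyl-3,4-dihydro-2H-chromen-2-one; 4 butanoyl chloride
Product: 5 6-butanoyl-7-hydroxy-5,8-dimethyl-3,4-dihydro-2H-chromen-2-one
Conditions: AlCl3 (3.5 equiv), ClCH2CH2Cl, 0 → 70 °C; then ice, 2 M HCl
Reagents that add atoms: none
Why: Friedel–Crafts acylation (O-acylation, then Fries migration) can only reach C6, the single free ring position, which lies ortho to the free hydroxyl and para to the lactone oxygen, while the 5-methyl group blocks the indanone rearrangement of dihydrocoumarins, and no stereocentre is created.

**Step 3**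
Reactants: 6 2-methylpropanoyl chloride (isobutyryl chloride); 7 ethoxyacetylene
Product: 9 3-ethoxy-4,4-dimethylcyclobut-2-en-1-one, via dimethylketene 8 (not isolated)
Conditions: Et3N (1.2 equiv), Et2O, 0 → 35 °C
Reagents that add atoms: none
Why: Dehydrochlorination gives dimethylketene, which undergoes the known regioselective [2+2] cycloaddition with the ynol ether, the nucleophilic terminal alkyne carbon bonding to the ketene carbonyl carbon, and no stereocentre is created.

**Step 4**
Reactants: 5 6-butanoyl-7-hydroxy-5,8-dimethyl-3,4-dihydro-2H-chromen-2-one; 9 3-ethoxy-4,4-dimethylcyclobut-2-en-1-one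
Product: 14 2-[(3-butanoyl-4,6-dihydroxy-2,5-dimethylphenyl)methyl]-3,5-dihydroxy-4,4-dimethylcyclohexa-2,5-dien-1-one, via dilithium enolate 10 (not isolated), via dilithium aldolate 11 (not isolated), via dilithium dienolate 12 (not isolated), via ethyl enol ether 13 (not isolated)
Conditions: 5, LiN(SiMe3)2 (2.3 equiv), THF, −78 °C; add 9, −78 → 45 °C; then 2 M aq HCl, THF, 40 °C
Reagents that add atoms: water, O
Why: Proposed new method: two equivalents of LiN(SiMe3)2 turn 5 into the phenoxide/lactone-enolate 10, whose C3 adds in the 1,2 sense (as in a Stork–Danheiser addition) to the strained, non-enolisable carbonyl C1 of vinylogous ester 9 and so makes the first bond in aldolate 11. The oxido group then drives a conrotatory 4π electrocyclic opening of the cyclobutene that cleaves C1–C4 and, by rotating outward, turns the lactone-bearing carbon inward, so that dienolate 12 is formed with this carbon cis to the C(OEt)=C(CH3)2 unit. The γ-carbon C(CH3)2 of 12 attacks the aryl-ester carbonyl in a vinylogous Dieckmann condensation, a 6-(enolendo)-exo-trig closure that makes the second bond, the quaternary carbon and the only new ring while the para-acylphenoxide leaves, whereas attack through the α-carbon or through oxygen would give strained four-membered rings and stays reversible. The closest known reaction types are the alkoxide-accelerated electrocyclic opening of the 1,2-adducts of organolithium reagents with cyclobutenones and squarate esters and the Dieckmann cyclisation of 4,4-dimethyl-3,5-dioxo esters. The selectivity needed is enolisation of the lactone beside the butanoyl group, which is secured because the first equivalent of base converts the ortho-hydroxyaryl ketone into a lithium chelate (a vinylogous carboxylate between two ortho substituents) that is less acidic than the aryl lactone and not electrophilic, and because deprotonation of the cyclic β-dicarbonyl product is the sink for all reversible pre-equilibria. The stereocentres of 11 and 12 are erased on the way to achiral 13, whose vinylogous ethyl ester is hydrolysed to 14 by the aqueous acid of the work-up.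

**Step 5**
Reactants: 14 2-[(3-butanoyl-4,6-dihydroxy-2,5-dimethylphenyl)methyl]-3,5-dihydroxy-4,4-dimethylcyclohexa-2,5-dien-1-one; 4 butanoyl chloride
Product: 16 2-butanoyl-6-[(3-butanoyl-4,6-dihydroxy-2,5-dimethylphenyl)methyl]-3,5-dihydroxy-4,4-dimethylcyclohexa-2,5-dien-1-one (target), via enol butanoate 15 (not isolated)
Conditions: 4 (1.1 equiv), Et3N (3 equiv), CH2Cl2, 0 °C; then DMAP (0.3 equiv), 25 °C; 1 M HCl work-up
Reagents that add atoms: none
Why: O-acylation of the most acidic enol followed by DMAP-catalysed O-to-C acyl migration (the standard C-acylation of cyclic 1,3-diones) should deliver the butanoyl group to the only carbon of ring A that still bears hydrogen, the chelated 2-acyl-1,3-dione anion being the thermodynamic sink to which any phenol ester is also funnelled by reversible acyl transfer, and no stereocentre is created.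

**Compound list**
1 | 2,5-dimethylbenzene-1,3-diol | Cc1cc(O)c(C)c(O)c1 | starting material
2 | acrylic acid | C=CC(=O)O | starting material
3 | 7-hydroxy-5,8-dimethyl-3,4-dihydro-2H-chromen-2-one | O=C1CCc2c(C)cc(O)c(C)c2O1 | intermediate
4 | butanoyl chloride | CCCC(=O)Cl | starting material
5 | 6-butanoyl-7-hydroxy-5,8-dimethyl-3,4-dihydro-2H-chromen-2-one | CCCC(=O)c1c(C)c2CCC(=O)Oc2c(C)c1O | intermediate
6 | 2-methylpropanoyl chloride | CC(C)C(=O)Cl | starting material
7 | ethoxyacetylene | C#COCC | starting material
8 | dimethylketene | CC(C)=C=O | intermediate
9 | 3-ethoxy-4,4-dimethylcyclobut-2-en-1-one | CCOC1=CC(=O)C1(C)C | intermediate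
10 | dilithium phenoxide/lactone enolate of 5 | [Li+].[Li+].[O-]C1=CCc2c(C)c(C(=O)CCC)c([O-])c(C)c2O1 | intermediate
11 | dilithium aldolate, lactone C3 bonded to C1 of the 3-ethoxy-4,4-dimethyl-1-oxidocyclobut-2-enyl unit (racemic mixture of diastereomers, both centres are lost later) | [Li+].[Li+].CCOC1=CC([O-])(C2Cc3c(C)c(C(=O)CCC)c([O-])c(C)c3OC2=O)C1(C)C | intermediate
12 | dilithium dienolate from ring opening, oxido group trans and lactone carbon cis to the C(OEt)=C(CH3)2 unit (racemic at lactone C3) | [Li+].[Li+].CCOC(=C(C)C)/C=C(/[O-])C1Cc2c(C)c(C(=O)CCC)c([O-])c(C)c2OC1=O | intermediate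
13 | 2-[(3-butanoyl-4,6-dihydroxy-2,5-dimethylphenyl)methyl]-5-ethoxy-3-hydroxy-4,4-dimethylcyclohexa-2,5-dien-1-one | CCOC1=CC(=O)C(Cc2c(C)c(C(=O)CCC)c(O)c(C)c2O)=C(O)C1(C)C | intermediate
14 | 2-[(3-butanoyl-4,6-dihydroxy-2,5-dimethylphenyl)methyl]-3,5-dihydroxy-4,4-dimethylcyclohexa-2,5-dien-1-one | O=C1C=C(O)C(C)(C)C(O)=C1Cc1c(C)c(C(=O)CCC)c(O)c(C)c1O | intermediate
15 | 6-[(3-butanoyl-4,6-dihydroxy-2,5-dimethylphenyl)methyl]-5-hydroxy-4,4-dimethyl-3-oxocyclohexa-1,5-dien-1-yl butanoate | CCCC(=O)OC1=CC(=O)C(C)(C)C(O)=C1Cc1c(C)c(C(=O)CCC)c(O)c(C)c1O | intermediate
16 | 2-butanoyl-6-[(3-butanoyl-4,6-dihydroxy-2,5-dimethylphenyl)methyl]-3,5-dihydroxy-4,4-dimethylcyclohexa-2,5-dien-1-one | CCCC(=O)C1=C(O)C(C)(C)C(O)=C(Cc2c(C)c(C(=O)CCC)c(O)c(C)c2O)C1=O | target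

Total step count: 5. Longest linear sequence: 4 steps (steps 1, 2, 4 and 5); step 3 is the side branch.

**Steps most likely to fail**

**Step 4.**
- The aldolate may revert to its components.
- It may also be drained in several ways before the hindered C(CH3)2 terminus closes: by conjugate addition–elimination at the ethoxy-bearing carbon, by acyl transfer from the aryl ester to the alkoxide, or by proton transfer within the dienolate.
- On warming, the lactone enolate may be lost through ketene formation.

The fallback sets out from 5 and comes back at 14. It makes the same two bonds in the reverse order by known polyketide chemistry. The dianion of commercial methyl 4-methyl-3-oxopentanoate (NaH, then n-BuLi, THF, 0 °C) is used in excess to cover the acidic protons of 5. Its γ-carbon is acylated by the lactone carbonyl of 5, giving methyl 7-(3-butanoyl-4,6-dihydroxy-2,5-dimethylphenyl)-4,4-dimethyl-3,5-dioxoheptanoate F1. This compound is isolated and closed by a Dieckmann condensation (NaOMe, MeOH, reflux) to 14.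

**Step 2.**
- Acyl transfer may stop at oxygen.
- Lewis-acid opening of the lactone and intermolecular acyl exchange may outrun migration into the crowded position between methyl and hydroxyl.

The fallback sets out from 1 and comes back at 5, with the order of events inverted. Compound 1 is C-acylated first, while both free hydroxyl groups still activate the ring (butanoic acid, BF3·OEt2, 90 °C, Friedel–Crafts acylation). This gives 1-(2,4-dihydroxy-3,6-dimethylphenyl)butan-1-one F2. The lactone ring is then annulated onto the last free ring position with 2 (CF3SO3H, toluene, reflux, hydroarylation and lactonisation with the non-chelated hydroxyl).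

**Step 5.**
- Acylation of the phenol oxygens may compete.
- The O-to-C migration may be incomplete.
- Amine-induced retro-Michael cleavage and scrambling of the methylene bridge may erode the step.

The fallback sets out from 14 and comes back at 16. It gives up chemoselective monoacylation for exhaustive acylation followed by selective deacylation. Excess butanoic anhydride, pyridine and DMAP should C-acylate ring A and esterify both phenols, giving the ring-B dibutanoate of 16 F3. Its two aryl esters are then cleaved by brief methanolysis (K2CO3, MeOH, 0 °C), which the chelated C-acyl groups survive.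

**Further compounds**
F1 | step 4 | methyl 7-(3-butanoyl-4,6-dihydroxy-2,5-dimethylphenyl)-4,4-dimethyl-3,5-dioxoheptanoate | COC(=O)CC(=O)C(C)(C)C(=O)CCc1c(C)c(C(=O)CCC)c(O)c(C)c1O
F2 | step 2 | 1-(2,4-dihydroxy-3,6-dimethylphenyl)butan-1-one | CCCC(=O)c1c(C)cc(O)c(C)c1O
F3 | step 5 | ring-B dibutanoate of 16 (both phenol oxygens acylated) | CCCC(=O)Oc1c(C)c(OC(=O)CCC)c(C(=O)CCC)c(C)c1CC1=C(O)C(C)(C)C(O)=C(C(=O)CCC)C1=O
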